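**Plan (labdane numbering: C1–C10 decalin, C11–C16 side chain)**

1. Retrosynthesis: the two acetates and the O-methyl group come off; the C7 carbinol goes back to the 8-en-7-one, which is the oxidative 1,3-transposition product of a C9 tertiary allylic alcohol, so the C9–C11 bond is cut to the side-chain iodide 5 and the bicyclic 7-en-9-one 15.
2. Ring A is then opened at C3–C4. The enabling feature is the oxygen-bearing C3 bonded directly to the gem-dimethyl quaternary C4, which sits on the ring-fusion carbon C5 of ring B: C4 can be a tertiary radical made by hydrogen-atom transfer to an isopropenyl group on C5, and C3 an aldehyde held on C10 by the C1–C2 tether. The precursor 13 is therefore a 6,6-dialkylated (R)-carvone that already contains ring B, C5, the C8 methyl and both C4 methyl carbons.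
3. Forward: carvone is methylated, then allylated at the future C10 (ring B with its quaternary centre); the allyl group becomes the propanal arm; ring A is closed by the radical cyclisation; C3–OH is methylated; the side chain is joined at C9; transposition, reduction, desilylation and acetylation finish.
4. Stereochemistry: C5 from (R)-carvone; C10 by allylation anti to the C5 isopropenyl group; C3 from the chair-like transition state of the ring closure; C7 by axial hydride addition to the enone; C13 from methyl (R)-3-methylglutarate.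

Key step: step 9

Remark: the half-ester 1 and (R)-carvone 6 are taken as purchasable, enantiopure materials; the 3β preference in step 9 is an expectation from the chair model, not an established result for this substrate.

**Step 1**
Reactants: 1 methyl (R)-3-methylglutarate
Product: 2 methyl (R)-5-hydroxy-3-methylpentanoate
Conditions: BH3·SMe2, THF, 0 °C to rt; then MeOH
Reagents that add atoms: none
Why: Borane reduces the free carboxylic acid far faster than the methyl ester (chemoselective acid reduction via the acyloxyborane), and the stereocentre is not involved.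

**Step 2**
Reactants: 2 methyl (R)-5-hydroxy-3-methylpentanoate
Product: 3 methyl (R)-5-[(tert-butyldimethylsilyl)oxy]-3-methylpentanoate
Conditions: TBSCl, imidazole, DMF, 0 °C to rt
Reagents that add atoms: tert-butyldimethylsilyl chloride, CC(C)(C)[Si](C)(C)Cl
Why: Imidazole-promoted silylation of the primary alcohol, run directly on crude 2 so that silylation outpaces lactonisation to the δ-lactone.

**Step 3**
Reactants: 3 methyl (R)-5-[(tert-butyldimethylsilyl)oxy]-3-methylpentanoate
Product: 4 (S)-5-[(tert-butyldimethylsilyl)oxy]-3-methylpentan-1-ol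
Conditions: LiAlH4, Et2O, 0 °C; then H2O, NaOH(aq)
Reagents that add atoms: none
Why: Hydride reduction of the ester to the primary alcohol; the silyl ether and the remote stereocentre are inert (the descriptor changes only because the priorities change).

**Step 4**
Reactants: 4 (S)-5-[(tert-butyldimethylsilyl)oxy]-3-methylpentan-1-ol
Product: 5 (R)-tert-butyl[(5-iodo-3-methylpentyl)oxy]dimethylsilane
Conditions: I2, PPh3, imidazole, CH2Cl2, 0 °C to rt
Reagents that add atoms: iodine, II
Why: Appel-type iodination (Garegg–Samuelsson conditions) through the alkoxyphosphonium salt, with SN2 displacement at an achiral primary carbon.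

**Step 5**
Reactants: 6 (R)-(−)-carvone
Product: 8 6-methylcarvone [(5R)-2,6-dimethyl-5-(prop-1-en-2-yl)cyclohex-2-en-1-one; both C6 epimers], via lithium dienolate 7 (not isolated)
Conditions: LiN(i-Pr)2, THF, −78 °C; then MeI, −78 to 0 °C
Reagents that add atoms: iodomethane, CI
Why: Kinetic α′-deprotonation of the enone gives the cross-conjugated dienolate, which is C-methylated (enolate alkylation); the new centre forms as an epimer mixture that is planarised again in step 6.

**Step 6**
Reactants: 8 6-methylcarvone
Product: 10 (5S,6S)-6-allyl-2,6-dimethyl-5-(prop-1-en-2-yl)cyclohex-2-en-1-one (allyl trans to isopropenyl), via lithium enolate 9 (not isolated)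
Conditions: LiN(i-Pr)2, THF, −78 °C; then allyl bromide, DMPU, −78 °C to rt
Reagents that add atoms: allyl bromide, C=CCBr
Why: Alkylation of the tetrasubstituted α′-enolate; allyl bromide approaches the face anti to the adjacent C5 isopropenyl group, which sets the quaternary carbon (later C10) with methyl cis and the three-carbon arm trans to isopropenyl, as the trans ring fusion requires.

**Step 7**
Reactants: 10 (5S,6S)-6-allyl-2,6-dimethyl-5-(prop-1-en-2-yl)cyclohex-2-en-1-one
Product: 12 (5S,6S)-6-(3-hydroxypropyl)-2,6-dimethyl-5-(prop-1-en-2-yl)cyclohex-2-en-1-one, via alkyl(disiamyl)borane 11 (not isolated)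
Conditions: Sia2BH (from BH3·THF and 2-methylbut-2-ene, 0 °C), THF, 0 °C; then 30% H2O2, pH 7 phosphate buffer, 0 °C to rt
Reagents that add atoms: hydrogen peroxide, OO
Why: Anti-Markovnikov hydroboration–oxidation in which the bulky dialkylborane selects the monosubstituted allyl alkene over the 1,1-disubstituted isopropenyl group (flanked by the quaternary carbon) and over the hindered conjugated ketone, while buffered peroxide oxidises the C–B bond without Weitz–Scheffer epoxidation of the enone.

**Step 8**
Reactants: 12 (5S,6S)-6-(3-hydroxypropyl)-2,6-dimethyl-5-(prop-1-en-2-yl)cyclohex-2-en-1-one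
Product: 13 3-[(1S,6S)-1,3-dimethyl-2-oxo-6-(prop-1-en-2-yl)cyclohex-3-en-1-yl]propanal
Conditions: TEMPO (cat.), PhI(OAc)2, CH2Cl2, rt
Reagents that add atoms: none
Why: Oxoammonium-mediated (TEMPO) oxidation stops at the aldehyde and touches neither alkene; no epimerisable centre is present.

**Step 9**
Reactants: 13 3-[(1S,6S)-1,3-dimethyl-2-oxo-6-(prop-1-en-2-yl)cyclohex-3-en-1-yl]propanal
Product: 14 (4aS,6S,8aS)-6-hydroxy-2,5,5,8a-tetramethyl-4a,5,6,7,8,8a-hexahydronaphthalen-1(4H)-one (trans-fused; 3β-OH, 5α-H, 10β-methyl in labdane terms)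
Conditions: Fe(acac)3 (30 mol %), PhSiH3 (2.5 equiv), EtOH, 60 °C, 0.02 M
Reagents that add atoms: none
Why: An iron hydride formed from Fe(acac)3, PhSiH3 and EtOH transfers a hydrogen atom to the CH2 terminus of the isopropenyl group (Markovnikov sense), the resulting tertiary C4 radical adds to the carbon of the C3 aldehyde, and the alkoxy radical is reduced by divalent iron and protonated by ethanol. The closest known reaction type is the iron-hydride, hydrogen-atom-transfer-initiated reductive radical cyclisation of alkene-tethered carbonyl compounds (Mukaiyama-type MHAT chemistry). Ring A closes in the 6-exo-trig mode onto the C=O group, and the trans ring fusion is inherited because the radical-bearing substituent on C5 and the aldehyde arm on C10 are already trans on ring B (step 6) and both lie equatorial in a chair-like transition state. C4 becomes the gem-dimethyl quaternary carbon (not stereogenic), and C3 is set by that chair, in which the aldehyde oxygen is expected to be pseudo-equatorial, away from the axial hydrogens on C1 and C5, giving the 3β (3S) alcohol. The step needs hydrogen-atom transfer to the electron-rich 1,1-disubstituted alkene and not to the electron-poor enone, which the polarity of the iron hydride should secure; the enone β-carbon cannot trap the radical intramolecularly (a four-membered ring would result) and dilution suppresses intermolecular conjugate addition. Reversal of the ring closure by β-scission of the alkoxy radical is the process to outrun, and fast reduction of that radical by the iron catalyst in ethanol is what should secure it.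

**Step 10**
Reactants: 14 (4aS,6S,8aS)-6-hydroxy-2,5,5,8a-tetramethyl-4a,5,6,7,8,8a-hexahydronaphthalen-1(4H)-one
Product: 15 (4aS,6S,8aS)-6-methoxy-2,5,5,8a-tetramethyl-4a,5,6,7,8,8a-hexahydronaphthalen-1(4H)-one
Conditions: Me3OBF4, 1,8-bis(dimethylamino)naphthalene, 4 Å MS, CH2Cl2, rt
Reagents that add atoms: trimethyloxonium tetrafluoroborate, C[O+](C)C.F[B-](F)(F)F
Why: O-Alkylation of the neopentylic secondary hydroxyl with a Meerwein salt under a non-nucleophilic amine base, so that no enolate of the enone is generated; the C3–O bond is untouched and the configuration is retained.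

**Step 11**
Reactants: 5 (R)-tert-butyl[(5-iodo-3-methylpentyl)oxy]dimethylsilane; 15 (4aS,6S,8aS)-6-methoxy-2,5,5,8a-tetramethyl-4a,5,6,7,8,8a-hexahydronaphthalen-1(4H)-one
Product: 17 15-[(tert-butyldimethylsilyl)oxy]-3β-methoxylabd-7-en-9-ol (13S; both C9 epimers), via alkyllithium 16 (not isolated)
Conditions: 5, t-BuLi (2.1 equiv), Et2O/pentane, −78 °C; then 15, −78 to 0 °C; then H2O
Reagents that add atoms: none
Why: Iodine–lithium exchange followed by 1,2-addition of the primary alkyllithium to the enone carbonyl, which has no α′-hydrogen because C10 is quaternary; attack opposite the axial C10 methyl is expected, but the C9 configuration is irrelevant since C9 becomes sp2 in step 12.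

**Step 12**
Reactants: 17 15-[(tert-butyldimethylsilyl)oxy]-3β-methoxylabd-7-en-9-ol
Product: 18 15-[(tert-butyldimethylsilyl)oxy]-3β-methoxylabd-8-en-7-one (3S,5R,10S,13S)
Conditions: pyridinium chlorochromate [C5H5NH][CrO3Cl], 4 Å MS, CH2Cl2, rt
Reagents that add atoms: pyridinium chlorochromate, [O-][Cr](=O)(=O)Cl.c1cc[nH+]cc1
Why: Dauben–Babler oxidative 1,3-transposition, in which the tertiary allylic chromate ester undergoes a [3,3] shift to the secondary C7 chromate that is oxidised to the tetrasubstituted 8-en-7-one; both C9 epimers converge and the silyl and methyl ethers are stable.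

**Step 13**
Reactants: 18 15-[(tert-butyldimethylsilyl)oxy]-3β-methoxylabd-8-en-7-one
Product: 19 15-[(tert-butyldimethylsilyl)oxy]-3β-methoxylabd-8-en-7β-ol (7S)
Conditions: NaBH4, CeCl3·7H2O, MeOH, −20 to 0 °C
Reagents that add atoms: none
Why: Luche 1,2-reduction of the enone; hydride should add axially to C7 from the α face (opposite the axial C10 methyl, the stereoelectronically preferred path for cyclohexenones), giving the pseudo-equatorial 7β alcohol.

**Step 14**
Reactants: 19 15-[(tert-butyldimethylsilyl)oxy]-3β-methoxylabd-8-en-7β-ol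
Product: 20 3β-methoxylabd-8-ene-7β,15-diol (3S,5R,7S,10S,13S)
Conditions: Bu4NF, THF, 0 °C to rt
Reagents that add atoms: none
Why: Fluoride-induced cleavage of the primary silyl ether; the allylic alcohol, the methyl ether and the tetrasubstituted alkene are inert.

**Step 15**
Reactants: 20 3β-methoxylabd-8-ene-7β,15-diol
Product: 21 3β-methoxylabd-8-ene-7β,15-diyl diacetate (3S,5R,7S,10S,13S; CNP0401666.1)
Conditions: Ac2O, pyridine, DMAP (cat.), CH2Cl2, rt
Reagents that add atoms: acetic anhydride, CC(=O)OC(C)=O
Why: DMAP-catalysed acylation of the primary and the secondary allylic hydroxyl at oxygen, so C7 keeps its configuration; the mildly basic medium avoids ionisation of the allylic acetate.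

**Compound list**

1 | methyl (R)-3-methylglutarate [(3R)-5-methoxy-3-methyl-5-oxopentanoic acid] | OC(=O)C[C@@H](C)CC(=O)OC | starting material
2 | methyl (R)-5-hydroxy-3-methylpentanoate | OCC[C@@H](C)CC(=O)OC | intermediate
3 | methyl (R)-5-[(tert-butyldimethylsilyl)oxy]-3-methylpentanoate | CC(C)(C)[Si](C)(C)OCC[C@@H](C)CC(=O)OC | intermediate
4 | (S)-5-[(tert-butyldimethylsilyl)oxy]-3-methylpentan-1-ol | CC(C)(C)[Si](C)(C)OCC[C@@H](C)CCO | intermediate
5 | (R)-tert-butyl[(5-iodo-3-methylpentyl)oxy]dimethylsilane | CC(C)(C)[Si](C)(C)OCC[C@@H](C)CCI | intermediate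
6 | (R)-(−)-carvone [(5R)-2-methyl-5-(prop-1-en-2-yl)cyclohex-2-en-1-one] | O=C1C(C)=CC[C@@H](C(C)=C)C1 | starting material
7 | lithium dienolate of carvone (α′-enolate, formed in the flask) | [Li]OC1=C[C@H](C(C)=C)CC=C1C | intermediate
8 | 6-methylcarvone [(5R)-2,6-dimethyl-5-(prop-1-en-2-yl)cyclohex-2-en-1-one, both C6 epimers] | O=C1C(C)=CC[C@@H](C(C)=C)C1C | intermediate
9 | lithium enolate of 6-methylcarvone (formed in the flask) | [Li]OC1=C(C)[C@H](C(C)=C)CC=C1C | intermediate
10 | (5S,6S)-6-allyl-2,6-dimethyl-5-(prop-1-en-2-yl)cyclohex-2-en-1-one (allyl trans to isopropenyl) | C=CC[C@]1(C)C(=O)C(C)=CC[C@H]1C(C)=C | intermediate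
11 | bis(3-methylbutan-2-yl){3-[(1S,6S)-1,3-dimethyl-2-oxo-6-(prop-1-en-2-yl)cyclohex-3-en-1-yl]propyl}borane (formed in the flask) | CC(C)C(C)B(CCC[C@]1(C)C(=O)C(C)=CC[C@H]1C(C)=C)C(C)C(C)C | intermediate
12 | (5S,6S)-6-(3-hydroxypropyl)-2,6-dimethyl-5-(prop-1-en-2-yl)cyclohex-2-en-1-one | OCCC[C@]1(C)C(=O)C(C)=CC[C@H]1C(C)=C | intermediate
13 | 3-[(1S,6S)-1,3-dimethyl-2-oxo-6-(prop-1-en-2-yl)cyclohex-3-en-1-yl]propanal | O=CCC[C@]1(C)C(=O)C(C)=CC[C@H]1C(C)=C | intermediate
14 | (4aS,6S,8aS)-6-hydroxy-2,5,5,8a-tetramethyl-4a,5,6,7,8,8a-hexahydronaphthalen-1(4H)-one | O[C@H]1CC[C@]2(C)C(=O)C(C)=CC[C@H]2C1(C)C | intermediate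
15 | (4aS,6S,8aS)-6-methoxy-2,5,5,8a-tetramethyl-4a,5,6,7,8,8a-hexahydronaphthalen-1(4H)-one | CO[C@H]1CC[C@]2(C)C(=O)C(C)=CC[C@H]2C1(C)C | intermediate
16 | {(3S)-5-[(tert-butyldimethylsilyl)oxy]-3-methylpentyl}lithium (formed in the flask) | [Li]CC[C@H](C)CCO[Si](C)(C)C(C)(C)C | intermediate
17 | 15-[(tert-butyldimethylsilyl)oxy]-3β-methoxylabd-7-en-9-ol (5α-H, 10β-methyl, 13S; both C9 epimers) | CO[C@H]1CC[C@]2(C)C(O)(CC[C@H](C)CCO[Si](C)(C)C(C)(C)C)C(C)=CC[C@H]2C1(C)C | intermediate
18 | 15-[(tert-butyldimethylsilyl)oxy]-3β-methoxylabd-8-en-7-one (3S,5R,10S,13S) | CO[C@H]1CC[C@]2(C)C(CC[C@H](C)CCO[Si](C)(C)C(C)(C)C)=C(C)C(=O)C[C@H]2C1(C)C | intermediate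
19 | 15-[(tert-butyldimethylsilyl)oxy]-3β-methoxylabd-8-en-7β-ol (3S,5R,7S,10S,13S) | CO[C@H]1CC[C@]2(C)C(CC[C@H](C)CCO[Si](C)(C)C(C)(C)C)=C(C)[C@@H](O)C[C@H]2C1(C)C | intermediate
20 | 3β-methoxylabd-8-ene-7β,15-diol (3S,5R,7S,10S,13S) | CO[C@H]1CC[C@]2(C)C(CC[C@H](C)CCO)=C(C)[C@@H](O)C[C@H]2C1(C)C | intermediate
21 | 3β-methoxylabd-8-ene-7β,15-diyl diacetate (3S,5R,7S,10S,13S; CNP0401666.1) | CO[C@H]1CC[C@]2(C)C(CC[C@H](C)CCOC(C)=O)=C(C)[C@@H](OC(C)=O)C[C@H]2C1(C)C | target

**Step count and risks**

Total step count: 15 (4 for the side-chain iodide 5, 11 in the main line). Longest linear sequence: 11 steps (steps 5–15, from carvone 6).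

Steps most likely to fail:

Step 9 (key ring closure). The ring closure onto the aldehyde is reversible: β-scission of the alkoxy radical can return the tertiary radical, which would then simply be reduced to an isopropyl group, and discrimination between the two chair-like transition states at C3 may be weak. The fallback changes the acceptor and moves C3 stereocontrol to a hydride reduction. It sets out from aldehyde 13, which I2 and aqueous NH3 in THF should convert into 3-[(1S,6S)-1,3-dimethyl-2-oxo-6-(prop-1-en-2-yl)cyclohex-3-en-1-yl]propanenitrile F1. Under the same Fe(acac)3/PhSiH3/EtOH conditions the tertiary radical should add to the nitrile carbon (6-exo-dig), and reduction of the iminyl radical gives the cyclic ketimine F2. Acidic aqueous work-up hydrolyses it to the 3,9-dione (4aS,8aS)-2,5,5,8a-tetramethyl-4a,5,8,8a-tetrahydronaphthalene-1,6(4H,7H)-dione F3. NaBH4 in MeOH/CH2Cl2 at −78 °C should then reduce only the saturated C3 ketone (the conjugated, doubly flanked C9 ketone reacts much more slowly), by axial attack from the α face away from the 4β and 10β methyl groups. The fallback comes back to the route at the 3β-alcohol 14.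

Step 11 (addition to the hindered C9 ketone). Steric shielding by the quaternary C10 and the C8 methyl may slow 1,2-addition enough that γ-deprotonation to the dienolate or consumption of the valuable alkyllithium competes. The fallback inverts the order of fragment union and ring-A closure, so that the addition is run early on the monocyclic 6,6-dialkylcarvone, with the cheap ketone in excess. It sets out from ketone 10 and alkyllithium 16, whose addition should give the tertiary allylic alcohol 6-allyl-1-{(3S)-5-[(tert-butyldimethylsilyl)oxy]-3-methylpentyl}-2,6-dimethyl-5-(prop-1-en-2-yl)cyclohex-2-en-1-ol F4. Pyridinium chlorochromate transposes it to the enone 4-allyl-3-{(3S)-5-[(tert-butyldimethylsilyl)oxy]-3-methylpentyl}-2,4-dimethyl-5-(prop-1-en-2-yl)cyclohex-2-en-1-one F5. Sia2BH then buffered H2O2 should give, through the alkyl(disiamyl)borane F6, the 4-(3-hydroxypropyl) enone F7. TEMPO/PhI(OAc)2 gives the propanal F8, and the iron-hydride cyclisation of step 9 closes ring A to 15-[(tert-butyldimethylsilyl)oxy]-3β-hydroxylabd-8-en-7-one F9. Me3OBF4 with 1,8-bis(dimethylamino)naphthalene then methylates C3–OH, and the fallback comes back to the route at enone 18.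

Step 7 (hydroboration–oxidation). Chemoselectivity may be lost through competing hydroboration of the isopropenyl group, borane reduction of the ketone, or nucleophilic epoxidation of the enone during the peroxide work-up. The fallback replaces hydroboration by a palladium-catalysed oxidation: a nitrite-modified, aldehyde-selective (anti-Markovnikov) Wacker oxidation with PdCl2(PhCN)2, CuCl2·2H2O and AgNO2 (all catalytic) under O2 in t-BuOH/MeNO2 at rt. This should leave the 1,1-disubstituted alkene and the enone alone and oxidise the monosubstituted allyl group, whose neighbouring quaternary carbon disfavours the methyl ketone. It sets out from 10 and comes back to the route at aldehyde 13, bypassing 12 and step 8; no new compound is made.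

**Further compounds**

F1 | step 9 | 3-[(1S,6S)-1,3-dimethyl-2-oxo-6-(prop-1-en-2-yl)cyclohex-3-en-1-yl]propanenitrile | N#CCC[C@]1(C)C(=O)C(C)=CC[C@H]1C(C)=C
F2 | step 9 | (4aS,8aS)-6-imino-2,5,5,8a-tetramethyl-4a,5,6,7,8,8a-hexahydronaphthalen-1(4H)-one | N=C1CC[C@]2(C)C(=O)C(C)=CC[C@H]2C1(C)C
F3 | step 9 | (4aS,8aS)-2,5,5,8a-tetramethyl-4a,5,8,8a-tetrahydronaphthalene-1,6(4H,7H)-dione | O=C1CC[C@]2(C)C(=O)C(C)=CC[C@H]2C1(C)C
F4 | step 11 | 6-allyl-1-{(3S)-5-[(tert-butyldimethylsilyl)oxy]-3-methylpentyl}-2,6-dimethyl-5-(prop-1-en-2-yl)cyclohex-2-en-1-ol (allyl trans to isopropenyl; both C1 epimers) | C=CC[C@]1(C)C(O)(CC[C@H](C)CCO[Si](C)(C)C(C)(C)C)C(C)=CC[C@H]1C(C)=C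
F5 | step 11 | 4-allyl-3-{(3S)-5-[(tert-butyldimethylsilyl)oxy]-3-methylpentyl}-2,4-dimethyl-5-(prop-1-en-2-yl)cyclohex-2-en-1-one (allyl trans to isopropenyl) | C=CC[C@]1(C)C(CC[C@H](C)CCO[Si](C)(C)C(C)(C)C)=C(C)C(=O)C[C@H]1C(C)=C
F6 | step 11 | alkyl(disiamyl)borane from hydroboration of the allyl group of F5 | CC(C)C(C)B(CCC[C@]1(C)C(CC[C@H](C)CCO[Si](C)(C)C(C)(C)C)=C(C)C(=O)C[C@H]1C(C)=C)C(C)C(C)C
F7 | step 11 | 3-{(3S)-5-[(tert-butyldimethylsilyl)oxy]-3-methylpentyl}-4-(3-hydroxypropyl)-2,4-dimethyl-5-(prop-1-en-2-yl)cyclohex-2-en-1-one | OCCC[C@]1(C)C(CC[C@H](C)CCO[Si](C)(C)C(C)(C)C)=C(C)C(=O)C[C@H]1C(C)=C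
F8 | step 11 | 3-[2-{(3S)-5-[(tert-butyldimethylsilyl)oxy]-3-methylpentyl}-1,3-dimethyl-4-oxo-6-(prop-1-en-2-yl)cyclohex-2-en-1-yl]propanal | O=CCC[C@]1(C)C(CC[C@H](C)CCO[Si](C)(C)C(C)(C)C)=C(C)C(=O)C[C@H]1C(C)=C
F9 | step 11 | 15-[(tert-butyldimethylsilyl)oxy]-3β-hydroxylabd-8-en-7-one | O[C@H]1CC[C@]2(C)C(CC[C@H](C)CCO[Si](C)(C)C(C)(C)C)=C(C)C(=O)C[C@H]2C1(C)C
F0 | step 7 | none | none
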